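**Retrosynthetic overview**
1. Target 11 comes from global O-debenzylation of the pentabenzyl ether 10.
2. 10 is cut at the flavanone C2–aryl bond: enantioselective palladium-catalysed conjugate addition of boronic acid 9 to the 2-unsubstituted chromone of 8 sets the only stereocentre, and the flavone enone stays untouched.
3. 8 is opened at both pyranone rings together: one-flask formylation, crossed Claisen condensation and double cyclodehydration of keto ester 5 with ethyl formate and acetophenone 1.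
4. 5 comes from SNAr of hydroquinone ketone 3 on methyl 4-fluorobenzoate 4; 3 comes from Elbs para-hydroxylation of 1, so 1 supplies ring A of both halves.
5. Ring order: all benzene rings are bought; the chromone ring and the flavone ring C close together in step 3; the chromone becomes the (2S)-flavanone in step 4.

Assumption: 1 is bought as a catalogue compound, and the (R)-ligand in step 4 is assigned by analogy with the known facial sense of this catalyst class (the enantiomeric ligand is used if the sense proves reversed).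

**Step 1**
Reactants: 1 1-[2,4-bis(benzyloxy)-6-hydroxyphenyl]ethan-1-one
Product: 3 1-[2,4-bis(benzyloxy)-3,6-dihydroxyphenyl]ethan-1-one, via aryl sulfate 2 (not isolated)
Conditions: K2S2O8 (1.1 equiv), 10% aq NaOH/pyridine, 0 → 20 °C, 24 h; unreacted 1 recovered at pH 5; then aq HCl, 85 °C, 1 h
Reagents that add atoms: potassium peroxodisulfate K2S2O8, [K+].[K+].[O-]S(=O)(=O)OOS(=O)(=O)[O-]
Why: Elbs persulfate oxidation, in which the phenolate is attacked by peroxodisulfate at the only free para position to give sulfate 2, which acid hydrolyses to the hydroquinone while the benzyl ethers survive.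

**Step 2**
Reactants: 3 1-[2,4-bis(benzyloxy)-3,6-dihydroxyphenyl]ethan-1-one; 4 methyl 4-fluorobenzoate
Product: 5 methyl 4-[3-acetyl-2,6-bis(benzyloxy)-4-hydroxyphenoxy]benzoate
Conditions: Cs2CO3 (1.2 equiv), DMSO, 110 °C, argon, 12 h
Reagents that add atoms: none
Why: Nucleophilic aromatic substitution (addition–elimination) in which the non-chelated phenoxide between the two benzyloxy groups displaces fluoride para to the ester, while the acetyl-chelated, carbonyl-conjugated hydroxyl is far less nucleophilic and stays free.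

**Step 3**
Reactants: 5 methyl 4-[3-acetyl-2,6-bis(benzyloxy)-4-hydroxyphenoxy]benzoate; 1 1-[2,4-bis(benzyloxy)-6-hydroxyphenyl]ethan-1-one
Product: 8 5,7-bis(benzyloxy)-2-(4-{[5,7-bis(benzyloxy)-4-oxo-4H-chromen-6-yl]oxy}phenyl)-4H-chromen-4-one, via keto aldehyde 6 (not isolated), via tetracarbonyl intermediate 7 (not isolated)
Conditions: a) 5, LiN(SiMe3)2 (2.2 equiv), THF, −78 °C; HCO2Et (1.05 equiv), −78 → 0 °C; b) dianion of 1 [1 (1.3 equiv), LiN(SiMe3)2 (4.0 equiv), THF, −78 → −10 °C] added, 0 → 45 °C, 6 h; c) AcOH (excess), THF distilled out, 105 °C, 2 h; one flask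
Reagents that add atoms: ethyl formate, CCOC=O
Why: Proposed new method: two crossed Claisen condensations run in sequence in one flask, where the dianion of 5 is C-formylated by ethyl formate to the stabilised β-keto aldehyde enolate 6, which is neither a carbon nucleophile nor an electrophile, so the dianion of 1 then attacks only the benzoate ester to give 7, and hot acetic acid closes both 1-(2-hydroxyaryl)-1,3-dicarbonyl units by hemiketal formation and dehydration to the chromone and the flavone ring at once; the closest known reactions are the formylation–cyclisation route to chromones and the lithium polyanion (Baker–Venkataraman-type) diketone route to flavones, and no stereocentre is formed.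

**Step 4**
Reactants: 8 5,7-bis(benzyloxy)-2-(4-{[5,7-bis(benzyloxy)-4-oxo-4H-chromen-6-yl]oxy}phenyl)-4H-chromen-4-one; 9 [4-(benzyloxy)phenyl]boronic acid
Product: 10 (2S)-5,7-bis(benzyloxy)-2-[4-(benzyloxy)phenyl]-6-{4-[5,7-bis(benzyloxy)-4-oxo-4H-chromen-2-yl]phenoxy}-2,3-dihydro-4H-chromen-4-one
Conditions: 9 (2.5 equiv), Pd(OCOCF3)2 (10 mol%), (R)-4-tert-butyl-2-(pyridin-2-yl)-4,5-dihydrooxazole (12 mol%), NH4PF6 (30 mol%), H2O (5 equiv), ClCH2CH2Cl, 60 °C, 24 h
Reagents that add atoms: none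
Why: Asymmetric conjugate addition of an arylboronic acid (Hayashi–Miyaura-type 1,4-addition under cationic divalent palladium with a chiral pyridine–oxazoline ligand), in which the aryl–palladium species inserts only the 2-unsubstituted chromone alkene, the β,β-disubstituted flavone enone is inert, and the ligand directs the aryl group to the face of C2 that gives the S configuration.

**Step 5**
Reactants: 10 (2S)-5,7-bis(benzyloxy)-2-[4-(benzyloxy)phenyl]-6-{4-[5,7-bis(benzyloxy)-4-oxo-4H-chromen-2-yl]phenoxy}-2,3-dihydro-4H-chromen-4-one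
Product: 11 (2S)-6-[4-(5,7-dihydroxy-4-oxo-4H-chromen-2-yl)phenoxy]-5,7-dihydroxy-2-(4-hydroxyphenyl)-2,3-dihydro-4H-chromen-4-one
Conditions: H2 (1 atm), Pd/C (10 wt% palladium on carbon), THF/MeOH 1:1, rt, stopped at complete debenzylation
Reagents that add atoms: none
Why: Catalytic hydrogenolysis of the five benzyl aryl ethers, which is much faster than reduction of the flavone alkene or the ketones and runs under neutral conditions, so C2 cannot epimerise by retro-oxa-Michael ring opening.

**Compound list**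
1 | 1-[2,4-bis(benzyloxy)-6-hydroxyphenyl]ethan-1-one | CC(=O)c1c(O)cc(OCc2ccccc2)cc1OCc1ccccc1 | starting material
2 | potassium 3-acetyl-2,6-bis(benzyloxy)-4-hydroxyphenyl sulfate | CC(=O)c1c(O)cc(OCc2ccccc2)c(OS(=O)(=O)[O-])c1OCc1ccccc1.[K+] | intermediate
3 | 1-[2,4-bis(benzyloxy)-3,6-dihydroxyphenyl]ethan-1-one | CC(=O)c1c(O)cc(OCc2ccccc2)c(O)c1OCc1ccccc1 | intermediate
4 | methyl 4-fluorobenzoate | COC(=O)c1ccc(F)cc1 | starting material
5 | methyl 4-[3-acetyl-2,6-bis(benzyloxy)-4-hydroxyphenoxy]benzoate | COC(=O)c1ccc(Oc2c(OCc3ccccc3)cc(O)c(C(C)=O)c2OCc2ccccc2)cc1 | intermediate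
6 | methyl 4-[2,6-bis(benzyloxy)-4-hydroxy-3-(3-oxopropanoyl)phenoxy]benzoate (present as its lithium enolate) | COC(=O)c1ccc(Oc2c(OCc3ccccc3)cc(O)c(C(=O)CC=O)c2OCc2ccccc2)cc1 | intermediate
7 | 1-[2,4-bis(benzyloxy)-6-hydroxyphenyl]-3-{4-[2,6-bis(benzyloxy)-4-hydroxy-3-(3-oxopropanoyl)phenoxy]phenyl}propane-1,3-dione | O=CCC(=O)c1c(O)cc(OCc2ccccc2)c(Oc2ccc(C(=O)CC(=O)c3c(O)cc(OCc4ccccc4)cc3OCc3ccccc3)cc2)c1OCc1ccccc1 | intermediate
8 | 5,7-bis(benzyloxy)-2-(4-{[5,7-bis(benzyloxy)-4-oxo-4H-chromen-6-yl]oxy}phenyl)-4H-chromen-4-one | O=c1ccoc2cc(OCc3ccccc3)c(Oc3ccc(-c4cc(=O)c5c(OCc6ccccc6)cc(OCc6ccccc6)cc5o4)cc3)c(OCc3ccccc3)c12 | intermediate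
9 | [4-(benzyloxy)phenyl]boronic acid | OB(O)c1ccc(OCc2ccccc2)cc1 | starting material
10 | (2S)-5,7-bis(benzyloxy)-2-[4-(benzyloxy)phenyl]-6-{4-[5,7-bis(benzyloxy)-4-oxo-4H-chromen-2-yl]phenoxy}-2,3-dihydro-4H-chromen-4-one | O=C1C[C@@H](c2ccc(OCc3ccccc3)cc2)Oc2cc(OCc3ccccc3)c(Oc3ccc(-c4cc(=O)c5c(OCc6ccccc6)cc(OCc6ccccc6)cc5o4)cc3)c(OCc3ccccc3)c21 | intermediate
11 | (2S)-6-[4-(5,7-dihydroxy-4-oxo-4H-chromen-2-yl)phenoxy]-5,7-dihydroxy-2-(4-hydroxyphenyl)-2,3-dihydro-4H-chromen-4-one (CNP0206535.1) | O=C1C[C@@H](c2ccc(O)cc2)Oc2cc(O)c(Oc3ccc(-c4cc(=O)c5c(O)cc(O)cc5o4)cc3)c(O)c21 | target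

**Step count**
Total: 5 steps. Longest linear sequence: 5 steps (1 → 3 → 5 → 8 → 10 → 11); compound 1 enters a second time in step 3.

**Steps most likely to fail, with fallbacks**

Step 3. The one-flask sequence may suffer from self-condensation of 5, formyl scrambling onto 1, or a sluggish Claisen reaction between two polyanions. The fallback closes the two rings separately and joins them by C–O coupling; it sets out from 1 and 3 and comes back at 8. The dianion of 1 (LiN(SiMe3)2, 3 equiv, THF, −78 °C) is acylated with 4-iodobenzoyl chloride to give 1-[2,4-bis(benzyloxy)-6-hydroxyphenyl]-3-(4-iodophenyl)propane-1,3-dione F1, which AcOH/NaOAc at 100 °C cyclises to 5,7-bis(benzyloxy)-2-(4-iodophenyl)-4H-chromen-4-one F2. In parallel, 3 is formylated (HCO2Et, NaH, THF, 0 °C → rt) and cyclised on acidic work-up (aq HCl/AcOH) to 5,7-bis(benzyloxy)-6-hydroxy-4H-chromen-4-one F3. Copper-catalysed Ullmann ether coupling of F2 with F3 (CuI 10 mol%, picolinic acid 20 mol%, K3PO4, DMSO, 90 °C) then gives 8.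

Step 4. The electron-rich 5,7-dialkoxychromone carrying a peri benzyloxy group may react slowly or with insufficient enantioselectivity. The fallback sets the stereocentre by kinetic resolution; it sets out from 8 and comes back at 10. Arylation of 8 with 9 under an achiral catalyst (Pd(OCOCF3)2, 2,2'-bipyridine, AcOH/THF/H2O, 60 °C) gives racemic 5,7-bis(benzyloxy)-2-[4-(benzyloxy)phenyl]-6-{4-[5,7-bis(benzyloxy)-4-oxo-4H-chromen-2-yl]phenoxy}-2,3-dihydro-4H-chromen-4-one F4. Asymmetric transfer hydrogenation ([RhCl(C5Me5){(R,R)-TsDPEN}] 1 mol%, HCO2H/Et3N 5:2, EtOAc, rt, to about 55% conversion) reduces the (2R)-ketone to the cis alcohol (2R,4R)-5,7-bis(benzyloxy)-2-[4-(benzyloxy)phenyl]-6-{4-[5,7-bis(benzyloxy)-4-oxo-4H-chromen-2-yl]phenoxy}-3,4-dihydro-2H-chromen-4-ol F5. Unreacted (2S)-ketone 10 is separated from F5 by chromatography; the flavone carbonyl is not reduced under these conditions.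

Step 2. The phenoxide is flanked by two benzyloxy groups and the fluoroarene is only moderately activated, so conversion or O-selectivity may be poor. The fallback replaces the substitution by a metal-catalysed coupling; it sets out from 3 and comes back at 5. Ullmann-type O-arylation of 3 with methyl 4-iodobenzoate (CuI 10 mol%, picolinic acid 20 mol%, K3PO4, DMSO, 90 °C, argon) gives 5 directly, and no new compound is made on this way (F0).

**Further compounds**
F0 | step 2 | none | none
F1 | step 3 | 1-[2,4-bis(benzyloxy)-6-hydroxyphenyl]-3-(4-iodophenyl)propane-1,3-dione | O=C(CC(=O)c1ccc(I)cc1)c1c(O)cc(OCc2ccccc2)cc1OCc1ccccc1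
F2 | step 3 | 5,7-bis(benzyloxy)-2-(4-iodophenyl)-4H-chromen-4-one | O=c1cc(-c2ccc(I)cc2)oc2cc(OCc3ccccc3)cc(OCc3ccccc3)c12
F3 | step 3 | 5,7-bis(benzyloxy)-6-hydroxy-4H-chromen-4-one | O=c1ccoc2cc(OCc3ccccc3)c(O)c(OCc3ccccc3)c12
F4 | step 4 | racemic 5,7-bis(benzyloxy)-2-[4-(benzyloxy)phenyl]-6-{4-[5,7-bis(benzyloxy)-4-oxo-4H-chromen-2-yl]phenoxy}-2,3-dihydro-4H-chromen-4-one | O=C1CC(c2ccc(OCc3ccccc3)cc2)Oc2cc(OCc3ccccc3)c(Oc3ccc(-c4cc(=O)c5c(OCc6ccccc6)cc(OCc6ccccc6)cc5o4)cc3)c(OCc3ccccc3)c21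
F5 | step 4 | (2R,4R)-5,7-bis(benzyloxy)-2-[4-(benzyloxy)phenyl]-6-{4-[5,7-bis(benzyloxy)-4-oxo-4H-chromen-2-yl]phenoxy}-3,4-dihydro-2H-chromen-4-ol | O[C@@H]1C[C@H](c2ccc(OCc3ccccc3)cc2)Oc2cc(OCc3ccccc3)c(Oc3ccc(-c4cc(=O)c5c(OCc6ccccc6)cc(OCc6ccccc6)cc5o4)cc3)c(OCc3ccccc3)c21
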